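The target is cut at the C8–O diaryl ether into a ring B aryliodonium salt (from olivetolic acid) and 6,8-dihydroxy-3-pentylisocoumarin. Read from C1 through C8a, C8, C7, C6, C5, C4a and C4 to C3, the isocoumarin carbons are one linear chain in which C1, C8, C6, C4a and C3 each carry (or carried) an oxygen, the mark of a folded polyketide. A 3,5,7-triketo ester holding C3 as a dioxolane is therefore folded in one flask: base joins C8a to C4a and aromatises carbocyclic ring A, then acid unmasks C3 and closes the O2–C1 lactone bond of pyranone ring C. Benzylation, metal-free O-arylation and hydrogenolysis complete the route.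

Key step: step 3

Assumption: olivetolic acid (2,4-dihydroxy-6-pentylbenzoic acid) and methyl 3,5-dioxohexanoate are taken as catalogue compounds, which avoids a carboxylation of olivetol of uncertain regiochemistry.

Step 1
Reactants: 1 methyl 3-oxooctanoate; 2 ethylene glycol
Product: 3 methyl 2-(2-pentyl-1,3-dioxolan-2-yl)acetate
Conditions: TsOH·H2O (cat.), toluene, reflux, Dean–Stark
Reagents that add atoms: none
Why: Acid-catalysed ketalisation of the ketone with azeotropic removal of water is routine for β-keto esters and leaves the methyl ester as the only acylating carbonyl of the fragment.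

Step 2
Reactants: 3 methyl 2-(2-pentyl-1,3-dioxolan-2-yl)acetate; 4 methyl 3,5-dioxohexanoate
Product: 5 methyl 3,5,7-trioxo-8-(2-pentyl-1,3-dioxolan-2-yl)octanoate
Conditions: 4 (2 equiv), LiN(i-Pr)2 (LDA, 6.2 equiv), THF, 0 °C; then 3 (1 equiv), −78 to 0 °C; AcOH quench, extractive work-up, crude product used directly
Reagents that add atoms: none
Why: Harris-type Claisen acylation, in which LDA turns 4 into its trianion, the terminal C6 carbanion (last formed, most nucleophilic) attacks the ester carbonyl of 3, and the second equivalent of trianion takes up the acidic proton of the new diketone methylene; 3,3-(ethylenedioxy) esters are established acyl donors toward β-keto ester polyanions.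

Step 3
Reactants: 5 methyl 3,5,7-trioxo-8-(2-pentyl-1,3-dioxolan-2-yl)octanoate
Product: 8 6,8-dihydroxy-3-pentyl-1H-isochromen-1-one (6,8-dihydroxy-3-pentylisocoumarin), via resorcylate ketal 6 (not isolated), via keto ester 7 (not isolated)
Conditions: 1 M aq KOH, N2, 0 °C to rt; then 6 M HCl to pH 1, THF, 50 °C, same flask
Reagents that add atoms: water, O
Why: Hydroxide converts 5 into its polyenolate, whose C8a carbon (between the ester and the C8 ketone) adds to the C4a ketone in a 6-(enolendo)-exo-trig aldol closure, and loss of water with enolisation of the C6 and C8 carbonyls aromatises ring A as resorcylate 6. Acidification hydrolyses the dioxolane to ketone 7, whose C3 enol oxygen attacks the hydrogen-bond-activated C1 ester carbon in a 6-exo-trig acyl substitution that expels methanol and closes ring C. The closest known reactions are the aldol cyclisation of 3,5,7-triketo esters to β-resorcylates in aqueous base and the acid-mediated enol lactonisation of 2-(2-oxoalkyl)benzoates to isocoumarins. No stereocenter is formed. The selectivity needed is aldol closure of C8a onto C4a over Claisen closure of C5 onto C1 and over any reaction at C3. The non-chelating KOH/water medium leaves the ester unactivated and favours the fast aldol–dehydration, and the dioxolane keeps C3 non-electrophilic and its neighbour C4 only singly activated until ring A is aromatic.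

Step 4
Reactants: 8 6,8-dihydroxy-3-pentyl-1H-isochromen-1-one
Product: 9 6-(benzyloxy)-8-hydroxy-3-pentyl-1H-isochromen-1-one
Conditions: BnBr (1.05 equiv), K2CO3 (1.1 equiv), acetone, rt to 40 °C
Reagents that add atoms: benzyl bromide, BrCc1ccccc1
Why: Williamson ether synthesis in which the 8-hydroxyl, held in a hydrogen bond by the peri C1 carbonyl, stays inert toward one equivalent of benzyl bromide and a carbonate base, so that only the free and more acidic 6-hydroxyl is benzylated.

Step 5
Reactants: 10 olivetolic acid (2,4-dihydroxy-6-pentylbenzoic acid)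
Product: 11 benzyl 2,4-bis(benzyloxy)-6-pentylbenzoate
Conditions: BnBr (3.5 equiv), K2CO3 (4 equiv), DMF, rt then 60 °C
Reagents that add atoms: benzyl bromide, BrCc1ccccc1
Why: Exhaustive Williamson-type O-alkylation in which the carboxylate is benzylated first at room temperature, removing the risk of decarboxylation, and warming with excess reagent then converts both phenols, including the chelated 2-hydroxyl, into benzyl ethers.

Step 6
Reactants: 11 benzyl 2,4-bis(benzyloxy)-6-pentylbenzoate
Product: 12 benzyl 4,6-bis(benzyloxy)-3-iodo-2-pentylbenzoate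
Conditions: N-iodosuccinimide (1.1 equiv), CF3CO2H (cat.), MeCN, 0 °C to rt
Reagents that add atoms: N-iodosuccinimide, O=C1CCC(=O)N1I
Why: Electrophilic aromatic iodination, in which of the two free ring positions the one ortho to one benzyloxy group, para to the other and next to the pentyl chain is attacked, because the position between the two benzyloxy groups is the hindered site that 1,3-dialkoxybenzenes generally avoid.

Step 7
Reactants: 12 benzyl 4,6-bis(benzyloxy)-3-iodo-2-pentylbenzoate; 13 1,3,5-trimethoxybenzene
Product: 15 [4,6-bis(benzyloxy)-3-(benzyloxycarbonyl)-2-pentylphenyl](2,4,6-trimethoxyphenyl)iodonium tosylate, via hydroxy(tosyloxy)iodane 14 (not isolated)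
Conditions: mCPBA (1.1 equiv), TsOH·H2O (1.1 equiv), MeCN, rt to 40 °C; then 13 (1.1 equiv), rt; precipitation from Et2O
Reagents that add atoms: p-toluenesulfonic acid, Cc1ccc(S(=O)(=O)O)cc1
Why: Known one-pot synthesis of aryl(2,4,6-trimethoxyphenyl)iodonium tosylates, in which mCPBA and TsOH oxidise the aryl iodide to the trivalent-iodine Koser-type species 14, which then substitutes the very electron-rich trimethoxybenzene by electrophilic aromatic substitution.

Step 8
Reactants: 9 6-(benzyloxy)-8-hydroxy-3-pentyl-1H-isochromen-1-one; 15 [4,6-bis(benzyloxy)-3-(benzyloxycarbonyl)-2-pentylphenyl](2,4,6-trimethoxyphenyl)iodonium tosylate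
Product: 16 benzyl 4,6-bis(benzyloxy)-3-{[6-(benzyloxy)-1-oxo-3-pentyl-1H-isochromen-8-yl]oxy}-2-pentylbenzoate
Conditions: KOt-Bu (1.05 equiv), THF, 0 °C; then 15 (1.2 equiv), rt to 40 °C
Reagents that add atoms: none
Why: Metal-free O-arylation of a phenoxide by ligand coupling at trivalent iodine, in which KOt-Bu breaks the 8-OH chelate, the phenoxide binds iodine, and the ring B aryl group (less electron-rich than the trimethoxyphenyl auxiliary and favoured by its two ortho substituents) is transferred to oxygen, while the absence of ortho hydrogens on both aryl groups excludes an aryne pathway.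

Step 9
Reactants: 16 benzyl 4,6-bis(benzyloxy)-3-{[6-(benzyloxy)-1-oxo-3-pentyl-1H-isochromen-8-yl]oxy}-2-pentylbenzoate
Product: 17 4,6-dihydroxy-3-[(6-hydroxy-1-oxo-3-pentyl-1H-isochromen-8-yl)oxy]-2-pentylbenzoic acid (CNP0439913.0)
Conditions: H2 (1 atm), 10% Pd/C, EtOAc, rt, stopped after uptake of 4 equiv H2; concentration below 30 °C
Reagents that add atoms: none
Why: Heterogeneous hydrogenolysis cleaves the three aryl benzyl ethers and the benzyl ester in one neutral operation at room temperature, where benzylic C–O cleavage should outpace hydrogenation of the trisubstituted C3=C4 enol-lactone double bond and the 2,4-dihydroxybenzoic acid is not exposed to heat that could decarboxylate it.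

Compound list (no compound contains a stereocenter)
1 | methyl 3-oxooctanoate | CCCCCC(=O)CC(=O)OC | starting material
2 | ethylene glycol | OCCO | starting material
3 | methyl 2-(2-pentyl-1,3-dioxolan-2-yl)acetate | CCCCCC1(CC(=O)OC)OCCO1 | intermediate
4 | methyl 3,5-dioxohexanoate | CC(=O)CC(=O)CC(=O)OC | starting material
5 | methyl 3,5,7-trioxo-8-(2-pentyl-1,3-dioxolan-2-yl)octanoate | COC(=O)CC(=O)CC(=O)CC(=O)CC1(CCCCC)OCCO1 | intermediate
6 | methyl 2,4-dihydroxy-6-[(2-pentyl-1,3-dioxolan-2-yl)methyl]benzoate (resorcylate ketal, not isolated) | CCCCCC1(Cc2cc(O)cc(O)c2C(=O)OC)OCCO1 | intermediate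
7 | methyl 2,4-dihydroxy-6-(2-oxoheptyl)benzoate (keto ester, not isolated) | CCCCCC(=O)Cc1cc(O)cc(O)c1C(=O)OC | intermediate
8 | 6,8-dihydroxy-3-pentyl-1H-isochromen-1-one | CCCCCc1cc2cc(O)cc(O)c2c(=O)o1 | intermediate
9 | 6-(benzyloxy)-8-hydroxy-3-pentyl-1H-isochromen-1-one | CCCCCc1cc2cc(OCc3ccccc3)cc(O)c2c(=O)o1 | intermediate
10 | olivetolic acid (2,4-dihydroxy-6-pentylbenzoic acid) | CCCCCc1cc(O)cc(O)c1C(=O)O | starting material
11 | benzyl 2,4-bis(benzyloxy)-6-pentylbenzoate | CCCCCc1cc(OCc2ccccc2)cc(OCc2ccccc2)c1C(=O)OCc1ccccc1 | intermediate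
12 | benzyl 4,6-bis(benzyloxy)-3-iodo-2-pentylbenzoate | CCCCCc1c(I)c(OCc2ccccc2)cc(OCc2ccccc2)c1C(=O)OCc1ccccc1 | intermediate
13 | 1,3,5-trimethoxybenzene | COc1cc(OC)cc(OC)c1 | starting material
14 | benzyl 4,6-bis(benzyloxy)-3-[hydroxy(tosyloxy)-λ3-iodanyl]-2-pentylbenzoate (not isolated) | CCCCCc1c(I(O)OS(=O)(=O)c2ccc(C)cc2)c(OCc2ccccc2)cc(OCc2ccccc2)c1C(=O)OCc1ccccc1 | intermediate
15 | [4,6-bis(benzyloxy)-3-(benzyloxycarbonyl)-2-pentylphenyl](2,4,6-trimethoxyphenyl)iodonium tosylate | CCCCCc1c([I+]c2c(OC)cc(OC)cc2OC)c(OCc2ccccc2)cc(OCc2ccccc2)c1C(=O)OCc1ccccc1.Cc1ccc(S(=O)(=O)[O-])cc1 | intermediate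
16 | benzyl 4,6-bis(benzyloxy)-3-{[6-(benzyloxy)-1-oxo-3-pentyl-1H-isochromen-8-yl]oxy}-2-pentylbenzoate | CCCCCc1cc2cc(OCc3ccccc3)cc(Oc3c(OCc4ccccc4)cc(OCc4ccccc4)c(C(=O)OCc4ccccc4)c3CCCCC)c2c(=O)o1 | intermediate
17 | 4,6-dihydroxy-3-[(6-hydroxy-1-oxo-3-pentyl-1H-isochromen-8-yl)oxy]-2-pentylbenzoic acid | CCCCCc1cc2cc(O)cc(Oc3c(O)cc(O)c(C(=O)O)c3CCCCC)c2c(=O)o1 | target

Total steps: 9. Longest linear sequence: 6 steps (steps 1, 2, 3, 4, 8 and 9); the ring B branch (steps 5, 6, 7) joins at step 8.

Steps most likely to fail

Step 3. The polyenolate may close in the Claisen sense (C5 onto C1) or by O-acylation to a 2-pyrone. The ester may also be hydrolysed and decarboxylated before ring A forms, or the lactonisation may stop at the open keto ester. The fallback removes the Claisen option by locking C1 and C8 in a dioxinone. It sets out from ketal ester 3, which acylates the LDA-derived dianion of the known keto-dioxinone 2,2-dimethyl-6-(2-oxopropyl)-4H-1,3-dioxin-4-one F1 (one step from 2,2,6-trimethyl-4H-1,3-dioxin-4-one by acetylation of its lithium dienolate). This should give the diketo-dioxinone 6-[2,4-dioxo-5-(2-pentyl-1,3-dioxolan-2-yl)pentyl]-2,2-dimethyl-4H-1,3-dioxin-4-one F2. Et3N in CH2Cl2 should then bring about the aldol aromatisation to the isopropylidene-protected resorcylate 7-hydroxy-2,2-dimethyl-5-[(2-pentyl-1,3-dioxolan-2-yl)methyl]-4H-1,3-benzodioxin-4-one F3. NaOMe in MeOH opens F3 to the methyl ester, which is compound 6, where the fallback rejoins the route. Isolated 6 is then taken to 8 by the acid half of step 3 (aqueous HCl, THF, 50 °C).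

Step 8. The trimethoxyphenyl group may be transferred in competition with the ring B aryl group. The ligand coupling may also be slow because both partners are hindered, and the base may open the lactone. The fallback is a copper-catalysed Ullmann diaryl ether synthesis that also makes step 7 unnecessary. It sets out from aryl iodide 12 and phenol 9 (CuI, picolinic acid, K3PO4, DMSO, 90 °C) and rejoins the route at 16; no new compound is made (F0).

Step 2. Proton transfer from the α-methylene of 3 to the trianion, followed by β-elimination that opens the dioxolane, may consume both partners. The triketo ester may also cyclise prematurely during work-up. The fallback replaces the Claisen acylation by an aldol addition and an oxidation. It sets out from 3, which i-Bu2AlH (CH2Cl2, −78 °C) should reduce to 2-(2-pentyl-1,3-dioxolan-2-yl)acetaldehyde F4. The trianion of 4 (LDA, THF, −78 °C) adds to F4 through its terminal carbon to give racemic methyl 7-hydroxy-3,5-dioxo-8-(2-pentyl-1,3-dioxolan-2-yl)octanoate F5. Dess–Martin periodinane (CH2Cl2, NaHCO3) then oxidises F5 to 5, where the route is rejoined.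

Further compounds
F1 | step 3 | 2,2-dimethyl-6-(2-oxopropyl)-4H-1,3-dioxin-4-one | CC(=O)CC1=CC(=O)OC(C)(C)O1
F2 | step 3 | 6-[2,4-dioxo-5-(2-pentyl-1,3-dioxolan-2-yl)pentyl]-2,2-dimethyl-4H-1,3-dioxin-4-one | CCCCCC1(CC(=O)CC(=O)CC2=CC(=O)OC(C)(C)O2)OCCO1
F3 | step 3 | 7-hydroxy-2,2-dimethyl-5-[(2-pentyl-1,3-dioxolan-2-yl)methyl]-4H-1,3-benzodioxin-4-one | CCCCCC1(Cc2cc(O)cc3OC(C)(C)OC(=O)c23)OCCO1
F0 | step 8 | none | none
F4 | step 2 | 2-(2-pentyl-1,3-dioxolan-2-yl)acetaldehyde | CCCCCC1(CC=O)OCCO1
F5 | step 2 | methyl 7-hydroxy-3,5-dioxo-8-(2-pentyl-1,3-dioxolan-2-yl)octanoate (racemic) | COC(=O)CC(=O)CC(=O)CC(O)CC1(CCCCC)OCCO1
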